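**Retrosynthetic overview**
1. The strategy rests on ring B (C5–C6–O7–C8–C1) and its one-carbon branch C4 on C5. This unit is the ring-contracted form of a 2-aryltetrahydropyran-4-one whose carbonyl carbon C4 lies between C5 and C1.
2. The ring A ether bond C4–O3 comes from a hydroxy lactone (C4 as carbonyl) by reduction and SN2 closure at the primary carbon C4. The acid-labile endo benzylic centres C2 and C6 are therefore never ionised.
3. The hydroxy lactone comes from a 3-diazo-5-(E)-arylidene pyranone. A photochemical Wolff shift moves C1 from C4 to C5 and water adds to the ketene. In the same flask C1=C2 is epoxidised and the new acid opens the oxirane at C2 from the rear.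
4. The oxirane oxygen is added after the contraction, not before, because an oxirane on C1 next to the ketene-derived enol would be lost by β-elimination.
5. The diazoketone comes from reductive aldol, dehydration and diazo transfer on the dihydropyranone of an asymmetric hetero-Diels–Alder reaction, which sets C6. Ring order: six-membered ring, then ring B, then ring A.

Key step: step 5

Notation: the core is numbered C1(OH), C2(Ar), O3, C4, C5(H), C6(Ar), O7, C8. Ring A is C1–C2–O3–C4–C5 and ring B is C5–C6–O7–C8–C1. Ar is 4-benzyloxy-3-methoxyphenyl.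
Assumption: the target SMILES is read as the endo,endo isomer (both aryl groups trans to the bridgehead OH and H), (3S,3aS,6R,6aR); the (R)-BINOL/Ti(OiPr)4 catalyst is taken to induce in the sense known for benzaldehyde, and the ligand antipode is used if the check on 4 shows the opposite.

**Step 1**
Reactants: 1 O-benzylvanillin; 2 (E)-1-methoxy-3-trimethylsilyloxybuta-1,3-diene
Product: 4 (2R)-2-Ar-2,3-dihydro-4H-pyran-4-one, via silyl aldol adduct 3 (not isolated)
Conditions: (R)-BINOL (20 mol %), Ti(OiPr)4 (10 mol %), 4 Å MS, Et2O, −20 °C; then CF3CO2H (cat.), CH2Cl2, 0 °C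
Reagents that add atoms: none
Why: This is a catalytic asymmetric hetero-Diels–Alder reaction in its Mukaiyama aldol–cyclisation form, in which the BINOLate–titanium complex exposes the Re face of the bound aldehyde to the diene terminus and sets C6 as R, after which acid closes O7–C8 with loss of the methoxy and silyl groups.

**Step 2**
Reactants: 4 (2R)-2-Ar-2,3-dihydro-4H-pyran-4-one; 1 O-benzylvanillin
Product: 6 (2R)-2-Ar-5-[Ar(hydroxy)methyl]tetrahydro-4H-pyran-4-one (epimers at C1 and C2), via lithium enolate 5 (not isolated)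
Conditions: LiBH(s-Bu)3 (1.0 equiv), THF, −78 °C; then 1, −78 °C; AcOH quench at −78 °C
Reagents that add atoms: none
Why: In this reductive aldol reaction, conjugate hydride addition at C8 of the vinylogous ester gives the enolate regiospecifically at C1 rather than C5, its aldol addition to 1 forms C1–C2, and the two new centres need no control because step 3 erases both.

**Step 3**
Reactants: 6 aldol adduct
Product: 8 (2R,5E)-2-Ar-5-(4-benzyloxy-3-methoxybenzylidene)tetrahydro-4H-pyran-4-one, via benzylic mesylate 7 (not isolated)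
Conditions: MsCl, Et3N (4 equiv), CH2Cl2, −20 → 0 °C
Reagents that add atoms: none
Why: Sulfonylation followed by E1cB elimination of the very labile p-alkoxybenzylic mesylate gives the arylidene ketone as the E isomer (aryl anti to the carbonyl, cis to C8), which avoids allylic strain with the C4 oxygen, and the weak amine base spares C6.

**Step 4**
Reactants: 8 E-arylidene ketone
Product: 11 (2S,5E)-2-Ar-5-(4-benzyloxy-3-methoxybenzylidene)-3-diazotetrahydro-4H-pyran-4-one, via lithium enolate 9 (not isolated), via trifluoroacetyl ketone 10 (not isolated)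
Conditions: LiN(SiMe3)2, THF, −78 °C; CF3CO2CH2CF3, −78 °C; 5 % aq. HCl wash; then MsN3, Et3N, H2O (1 equiv), MeCN, rt
Reagents that add atoms: methanesulfonyl azide, CS(=O)(=O)N=[N+]=[N-]
Why: In this detrifluoroacetylative diazo transfer, C5 is the only enolisable position of the enone, its kinetic enolate is C-acylated, and the activated 1,3-dicarbonyl compound takes N2 from the sulfonyl azide with loss of the trifluoroacetyl group, while the low temperature keeps the enolate from expelling O7 so that C6 is preserved (the descriptor changes to S only by priority).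

**Step 5**
Reactants: 11 arylidene diazoketone
Product: 15 (3S,3aS,6R,6aR)-3,6-di-Ar-3a-hydroxytetrahydro-1H,3H-furo[3,4-c]furan-1-one, via vinylketene 12 (not isolated), via cis unsaturated acid 13 (not isolated), via spiro-epoxy acid 14 (not isolated)
Conditions: hν (440 nm LED), THF/H2O 10:1, 0 °C; concentrate cold, dry; then DMDO (acetone solution, 1.1 equiv), CH2Cl2, −40 → 0 °C
Reagents that add atoms: water, O; dimethyldioxirane, CC1(C)OO1
Why: Light absorbed by the s-Z-locked cyclic diazoketone expels N2 with a concerted 1,2-shift of C1 from C4 to C5 (photochemical Wolff ring contraction, known for 2-diazocycloalkanones and for α′-diazo enones), so ring B closes by contraction of the six-membered ring and C4 is extruded as the carbonyl carbon of vinylketene 12, with the C1=C2 geometry and C6 untouched. Water adds to C4 and the dienol is protonated kinetically at its α carbon C5, as is usual for vinylketene hydration, from the face opposite the C6 aryl group, which allylic strain with the exocyclic C4 unit turns pseudoaxial; this sets C5 with H trans and carboxyl cis to that aryl (13). DMDO then epoxidises the electron-rich trisubstituted styrene bond from the face left open by the C5 carboxyl and the C6 aryl, which sets C1 with its oxygen cis to H5 (14). The carboxyl lies opposite the oxirane oxygen and opens the C2–O bond from the rear (epoxy-acid lactonisation, known for epoxidised β,γ-unsaturated acids); because both oxirane carbons end up in ring A the closure is 5-endo with respect to the epoxide and depends on the loose transition state at the p-alkoxybenzylic carbon, and anti opening of an oxirane whose aryl is cis to C8 sets C2 with the aryl endo. The oxygen atom is brought in only after the contraction because an oxirane already on C1 would be ejected by the enol that ketene hydration produces, which is the known fate of α,β-epoxy diazoketones (they give γ-hydroxy enoic acid derivatives). The step needs Wolff shift rather than 1,2-hydride shift from C6 (secured by the s-Z geometry and direct singlet excitation), no E/Z leakage (irradiation in the long-wavelength diazo band, where the products are transparent), and attack at C2 rather than C1 (benzylic activation and the strain of the alternative β-lactone).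

**Step 6**
Reactants: 15 hydroxy lactone
Product: 16 (3S,4R,5R)-5-Ar-3-[(S)-Ar(hydroxy)methyl]-4-(hydroxymethyl)tetrahydrofuran-3-ol
Conditions: LiAlH4, THF, 0 °C; aq. potassium sodium tartrate work-up
Reagents that add atoms: none
Why: Hydride reduction of the lactone cleaves the acyl C4–O3 bond and leaves O3 on C2, so no stereocentre is touched, and reduction at 0 °C is faster than any retro-aldol cleavage of the β-hydroxy carbonyl unit.

**Step 7**
Reactants: 16 triol
Product: 18 (3S,3aS,6R,6aR)-3,6-di-Ar-tetrahydro-1H,3H-furo[3,4-c]furan-3a-ol, via primary tosylate 17 (not isolated)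
Conditions: TsCl (1.1 equiv), pyridine, 0 → 40 °C
Reagents that add atoms: none
Why: Selective sulfonylation of the only primary hydroxyl and intramolecular Williamson-type 5-exo-tet displacement at C4 by the cis-held C2 hydroxyl close ring A without breaking a bond at C2, so the endo aryl is kept, and the weak base leaves the C1 hydroxyl un-ionised, which holds back oxetane formation and Grob fragmentation.

**Step 8**
Reactants: 18 dibenzyl ether
Product: 19 target, (3S,3aS,6R,6aR)-3,6-bis(4-hydroxy-3-methoxyphenyl)tetrahydro-1H,3H-furo[3,4-c]furan-3a-ol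
Conditions: H2 (1 atm), 10 % Pd/C, EtOAc, rt, stopped when 18 is consumed
Reagents that add atoms: none
Why: In this catalytic hydrogenolysis the two aryl benzyl ethers are cleaved faster than the ring benzylic C–O bonds at C2 and C6, and the neutral aprotic medium avoids acid-catalysed epimerisation of the endo aryl groups.

**Compound list**
1 | O-benzylvanillin (4-benzyloxy-3-methoxybenzaldehyde) | COc1cc(C=O)ccc1OCc1ccccc1 | starting material
2 | (E)-1-methoxy-3-trimethylsilyloxybuta-1,3-diene | CO/C=C/C(=C)O[Si](C)(C)C | starting material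
3 | (1E,5R)-5-(4-benzyloxy-3-methoxyphenyl)-1-methoxy-5-trimethylsilyloxypent-1-en-3-one | COc1cc([C@@H](CC(=O)/C=C/OC)O[Si](C)(C)C)ccc1OCc1ccccc1 | intermediate
4 | (2R)-2-(4-benzyloxy-3-methoxyphenyl)-2,3-dihydro-4H-pyran-4-one | COc1cc([C@@H]2OC=CC(=O)C2)ccc1OCc1ccccc1 | intermediate
5 | lithium enolate (C1=C4) of (2R)-2-(4-benzyloxy-3-methoxyphenyl)tetrahydropyran-4-one | COc1cc([C@@H]2OCC=C([O-])C2)ccc1OCc1ccccc1.[Li+] | intermediate
6 | (2R)-2-(4-benzyloxy-3-methoxyphenyl)-5-[(4-benzyloxy-3-methoxyphenyl)(hydroxy)methyl]tetrahydro-4H-pyran-4-one, epimers at C1 and C2 | COc1cc([C@@H]2OCC(C(O)c3ccc(OCc4ccccc4)c(OC)c3)C(=O)C2)ccc1OCc1ccccc1 | intermediate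
7 | benzylic methanesulfonate of 6 | COc1cc([C@@H]2OCC(C(OS(C)(=O)=O)c3ccc(OCc4ccccc4)c(OC)c3)C(=O)C2)ccc1OCc1ccccc1 | intermediate
8 | (2R,5E)-2-(4-benzyloxy-3-methoxyphenyl)-5-(4-benzyloxy-3-methoxybenzylidene)tetrahydro-4H-pyran-4-one | COc1cc([C@@H]2OC/C(=C\c3ccc(OCc4ccccc4)c(OC)c3)C(=O)C2)ccc1OCc1ccccc1 | intermediate
9 | lithium enolate (C5=C4) of 8 | COc1cc([C@@H]2OC/C(=C\c3ccc(OCc4ccccc4)c(OC)c3)C([O-])=C2)ccc1OCc1ccccc1.[Li+] | intermediate
10 | 3-trifluoroacetyl derivative of 8 (acyl group on C5) | COc1cc([C@@H]2OC/C(=C\c3ccc(OCc4ccccc4)c(OC)c3)C(=O)C2C(=O)C(F)(F)F)ccc1OCc1ccccc1 | intermediate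
11 | (2S,5E)-2-(4-benzyloxy-3-methoxyphenyl)-5-(4-benzyloxy-3-methoxybenzylidene)-3-diazotetrahydro-4H-pyran-4-one | COc1cc([C@@H]2OC/C(=C\c3ccc(OCc4ccccc4)c(OC)c3)C(=O)C2=[N+]=[N-])ccc1OCc1ccccc1 | intermediate
12 | vinylketene: 2-aryl-4-arylidenetetrahydrofuran-3-ylidene ketene, aryl of C2 cis to C8, C6 as in 11 | COc1cc([C@@H]2OC/C(=C\c3ccc(OCc4ccccc4)c(OC)c3)C2=C=O)ccc1OCc1ccccc1 | intermediate
13 | (2R,3S,4Z)-2-(4-benzyloxy-3-methoxyphenyl)-4-(4-benzyloxy-3-methoxybenzylidene)tetrahydrofuran-3-carboxylic acid | COc1cc([C@@H]2OC/C(=C\c3ccc(OCc4ccccc4)c(OC)c3)[C@@H]2C(=O)O)ccc1OCc1ccccc1 | intermediate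
14 | (2R,3S,6R,7R)-2,6-bis(4-benzyloxy-3-methoxyphenyl)-1,5-dioxaspiro[2.4]heptane-7-carboxylic acid | COc1cc([C@@H]2OC[C@@]3(O[C@@H]3c3ccc(OCc4ccccc4)c(OC)c3)[C@@H]2C(=O)O)ccc1OCc1ccccc1 | intermediate
15 | (3S,3aS,6R,6aR)-3,6-bis(4-benzyloxy-3-methoxyphenyl)-3a-hydroxytetrahydro-1H,3H-furo[3,4-c]furan-1-one | COc1cc([C@@H]2OC[C@@]3(O)[C@@H]2C(=O)O[C@H]3c2ccc(OCc4ccccc4)c(OC)c2)ccc1OCc1ccccc1 | intermediate
16 | (3S,4R,5R)-5-(4-benzyloxy-3-methoxyphenyl)-3-[(S)-(4-benzyloxy-3-methoxyphenyl)(hydroxy)methyl]-4-(hydroxymethyl)tetrahydrofuran-3-ol | COc1cc([C@@H]2OC[C@@]([C@@H](O)c3ccc(OCc4ccccc4)c(OC)c3)(O)[C@@H]2CO)ccc1OCc1ccccc1 | intermediate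
17 | primary p-toluenesulfonate (at C4) of 16 | COc1cc([C@@H]2OC[C@@]([C@@H](O)c3ccc(OCc4ccccc4)c(OC)c3)(O)[C@@H]2COS(=O)(=O)c5ccc(C)cc5)ccc1OCc1ccccc1 | intermediate
18 | (3S,3aS,6R,6aR)-3,6-bis(4-benzyloxy-3-methoxyphenyl)tetrahydro-1H,3H-furo[3,4-c]furan-3a-ol | COc1cc([C@@H]2OC[C@@]3(O)[C@@H]2CO[C@H]3c2ccc(OCc4ccccc4)c(OC)c2)ccc1OCc1ccccc1 | intermediate
19 | (3S,3aS,6R,6aR)-3,6-bis(4-hydroxy-3-methoxyphenyl)tetrahydro-1H,3H-furo[3,4-c]furan-3a-ol (CNP0138682.2) | COc1cc([C@@H]2OC[C@@]3(O)[C@@H]2CO[C@H]3c2ccc(O)c(OC)c2)ccc1O | target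

**Step count**
Total step count: 8. Longest linear sequence: 8 steps (1 to 19; compound 1 enters twice).

**Steps most likely to fail**

*Step 5.* Three processes could spoil it:
- E to Z photoisomerisation of the arylidene unit before N2 is lost.
- Incomplete facial selectivity in the protonation of C5.
- Partial ionisation of the oxirane at C2, which would erode the inversion or allow a semipinacol shift.

The fallback sets out from 11. Irradiation in THF/MeOH gives methyl ester F1, a stable compound from which geometric or C5 isomers can be removed by chromatography. i-Bu2AlH (CH2Cl2, −78 °C) reduces it to homoallylic alcohol F2. DMDO, attacking from the face anti to the hydroxymethyl and aryl groups, gives epoxy alcohol F3. Its primary hydroxyl, as the alkoxide after addition of NaH if the oxirane persists, opens C2 from the rear. This is the known cyclisation of 3,4-epoxy alcohols with an aryl-activated terminus to 3-hydroxytetrahydrofurans. The fallback comes back to the route at 18 and bypasses 15 to 17.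

*Step 2.* Three processes could spoil it:
- Proton exchange between the enolate and the carbonyl compounds, with loss of the C1 regiochemistry.
- Retro-aldol cleavage on warming.
- Hydride transfer to the aldehyde.

The fallback sets out from 4. The same conjugate reduction is quenched with Me3SiCl to give silyl enol ether F4, which can be purified. A Mukaiyama aldol addition to 1 (BF3·OEt2, CH2Cl2, −78 °C) then forms C1–C2 under non-basic conditions. The fallback comes back to the route at 6.

*Step 7.* Competing sulfonylation of the benzylic C2 hydroxyl, followed by ionisation and epimerisation, could spoil it, as could sluggish closure on the concave face. The fallback sets out from 15. i-Bu2AlH (toluene, −78 °C) stops at lactol F5. Ionic reduction with Et3SiH/BF3·OEt2 (CH2Cl2, −78 °C) removes the anomeric hydroxyl through the cyclic oxocarbenium ion, which should form faster than either benzylic ether ionises at that temperature. The fallback comes back to the route at 18.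

**Further compounds**
F1 | step 5 | methyl (2R,3S,4Z)-2-(4-benzyloxy-3-methoxyphenyl)-4-(4-benzyloxy-3-methoxybenzylidene)tetrahydrofuran-3-carboxylate | COc1cc([C@@H]2OC/C(=C\c3ccc(OCc4ccccc4)c(OC)c3)[C@@H]2C(=O)OC)ccc1OCc1ccccc1
F2 | step 5 | [(2R,3R,4Z)-2-(4-benzyloxy-3-methoxyphenyl)-4-(4-benzyloxy-3-methoxybenzylidene)tetrahydrofuran-3-yl]methanol | COc1cc([C@@H]2OC/C(=C\c3ccc(OCc4ccccc4)c(OC)c3)[C@@H]2CO)ccc1OCc1ccccc1
F3 | step 5 | [(2R,3S,6R,7R)-2,6-bis(4-benzyloxy-3-methoxyphenyl)-1,5-dioxaspiro[2.4]heptan-7-yl]methanol | COc1cc([C@@H]2OC[C@@]3(O[C@@H]3c3ccc(OCc4ccccc4)c(OC)c3)[C@@H]2CO)ccc1OCc1ccccc1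
F4 | step 2 | (2R)-2-(4-benzyloxy-3-methoxyphenyl)-4-trimethylsilyloxy-3,6-dihydro-2H-pyran | COc1cc([C@@H]2OCC=C(O[Si](C)(C)C)C2)ccc1OCc1ccccc1
F5 | step 7 | (3S,3aS,6R,6aR)-3,6-bis(4-benzyloxy-3-methoxyphenyl)tetrahydro-1H,3H-furo[3,4-c]furan-1,3a-diol (lactol, anomers) | COc1cc([C@@H]2OC[C@@]3(O)[C@@H]2C(O)O[C@H]3c2ccc(OCc4ccccc4)c(OC)c2)ccc1OCc1ccccc1
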